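The numbers in the tables were generated by integration for substances that don't exist; noise was put on by code.

Late in the alder run the selectivity c_Q/c_G, as read, was still falling, and it stood at 4.04 at 1.25 d and 1.60 at 5.00 d, so I went to logarithms. Those readings give −0.666 decades of ratio per decade of time, a log-log slope I called the ratio slope.

all flasks: J 0.050 M
- alder: E 2 equiv; run made earlier
- flask: E 1.00 equiv; time 15 d

alder run (percent of the J charged)

| time / d | Q / % | G / % |
|---|---|---|
| 0.625 | 8.3 | 1.9 |
| 1.25 | 20.6 | 5.1 |
| 2.08 | 29.3 | 10.0 |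
| 2.50 | 32.1 | 11.5 |
| 3.00 | 33.7 | 13.3 |
| 4.00 | 33.9 | 17.8 |
| 5.00 | 33.2 | 20.7 |

(readings scatter by 0.5 percentage points)

* ratio of Q to G at 5.0 h
* ratio of Q to G at 15 d
* which of Q and G there is more of at 15 d



Time was the first setting. Going from 5.00 d to 15 d is 0.477 of a decade, so by hand I put the ratio at 0.771, less than one, and expected G ahead. At the other end, 5.0 h lies before the first reading, so I kept that reading's ratio, 4.37. E was the second setting, 1.00 equiv in the flask against 2 equiv in the alder run. I guessed that E paces a supply shared by Q and G, and so left both ratios unchanged, though this stayed a guess, as the alder run had a single charge of E. c_J stayed at 0.050 M.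

The forecast gave 4.3 (range 3.2 to 5.8) at 5.0 h and 0.5 (range 0.2 to 1.1) at 15 d, with G ahead, on the ground that “Q drains to G”. Its late ratio was lower than mine.

The flask gave 5.28 at 5.0 h and 0.733 at 15 d, with G ahead, 34.1% against 25.0% of the J charged.

    Q ⇌ Z (K = 0.440, k = 0.399 h⁻¹)
    J + E → D + X (k = 0.530 M⁻¹ h⁻¹)
    D ⇌ G (K = 2.60, k = 0.00672 h⁻¹)
    D ⇌ Q (K = 1.20, k = 0.0486 h⁻¹)

The ratio slope landed 0.0220 of a decade above the flask at 15 d, while the forecast lay 0.166 of a decade below it. For the neighbour flask charged with 4.00 equiv of E, the same reckoning again gives 0.771. That neighbour flask stood at 0.648, lower by 0.0755 of a decade, with G at 40.6% of the J charged.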